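**Plan**
1. The ring B acetate comes off last. Ring A (C1 carries CH2O-palmitoyl, C2 the aryloxy group, C3 OH, C5 OMe) is cut at C2–C3, C3–C4 and C5–C6 into a 4-aryloxy-3-(palmitoyloxymethyl)cyclobutenone (C3, C2, C1, C6) and methoxyacetylene (C4, C5).
2. Feature used: ring A is a 1-hydroxy-3-methoxybenzene with C4–H between the two oxygens and the aryloxy-bearing C2 beside the phenol carbon C3. A vinylketene and an ynol ether assemble exactly this pattern with all three ring A oxygens already told apart.
3. The cyclobutenone is cut at its two ring bonds to the former alkyne carbons into the keteniminium ion of an α-aryloxy-N,N-dimethylacetamide (from orcinol and 2-chloro-N,N-dimethylacetamide) and propargyl palmitate.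
4. Forward: ring B is bought as orcinol, etherified and acetylated; the palmitoyl chain is joined to propargyl alcohol at the outset; the four-membered ring is closed by [2+2] cycloaddition; ring A is then formed by benzannulation; deacetylation ends the route.
5. Stereochemistry: the target has no stereocentre; the one sp3 centre of the cyclobutenone is carried racemic and is erased when ring A aromatizes.

Key step: step 6

Remark: methoxyacetylene is volatile and not a dependable catalogue item, so it is made in the route and used as a cold, titrated toluene solution.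

**Route**

Step 1
Reactants: 1 orcinol; 2 2-chloro-N,N-dimethylacetamide
Product: 3 2-(3-hydroxy-5-methylphenoxy)-N,N-dimethylacetamide
Conditions: K2CO3 (1.1 equiv), NaI (0.1 equiv), acetone, reflux; 1 in threefold excess
Reagents that add atoms: none
Why: Williamson ether synthesis in which the phenoxide of the symmetric diol displaces chloride from the activated α-chloro amide; the excess of 1 should keep double alkylation low, and the two hydroxyls are equivalent, so no regiochemical question arises.

Step 2
Reactants: 3 2-(3-hydroxy-5-methylphenoxy)-N,N-dimethylacetamide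
Product: 4 3-[2-(dimethylamino)-2-oxoethoxy]-5-methylphenyl acetate
Conditions: Ac2O, pyridine, 4-(dimethylamino)pyridine (cat.), CH2Cl2, 0 °C to rt
Reagents that add atoms: acetic anhydride, CC(=O)OC(C)=O
Why: Standard O-acetylation of a phenol under nucleophilic catalysis; the acetate is chosen over a silyl ether because it lowers the nucleophilicity of ring B toward the keteniminium ion of step 5 (a dioxygenated aryloxyacetyl unit is otherwise prone to close to a benzofuranone) and can later be removed from a phenol beside an alkyl ester.

Step 3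
Reactants: 5 propargyl alcohol; 6 palmitoyl chloride
Product: 7 prop-2-yn-1-yl hexadecanoate
Conditions: Et3N, 4-(dimethylamino)pyridine (cat.), CH2Cl2, 0 °C to rt
Reagents that add atoms: none
Why: Acylation of a primary alcohol by an acid chloride in the presence of an amine base, to which the terminal alkyne is inert.

Step 4
Reactants: 8 chloroacetaldehyde dimethyl acetal
Product: 10 methoxyacetylene, via sodium methoxyacetylide 9 (not isolated)
Conditions: NaNH2 (3 equiv), liquid NH3, −33 °C; NH3 evaporated; then saturated aqueous NaCl, −20 °C, product distilled into cold toluene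
Reagents that add atoms: none
Why: Twofold base-induced elimination (loss of methanol and of hydrogen chloride) from the chloroacetal gives the acetylide, which is protonated on aqueous quench; this is the classical preparation of alkoxyacetylenes from chloroacetaldehyde acetals.

Step 5
Reactants: 4 3-[2-(dimethylamino)-2-oxoethoxy]-5-methylphenyl acetate; 7 prop-2-yn-1-yl hexadecanoate
Product: 13 {4-[3-(acetyloxy)-5-methylphenoxy]-3-oxocyclobut-1-en-1-yl}methyl hexadecanoate (racemic), via keteniminium triflate 11 (not isolated), via cyclobuteniminium triflate 12 (not isolated)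
Conditions: Tf2O (1.2 equiv), 2,4,6-collidine (1.2 equiv), 7 (3 equiv), ClCH2CH2Cl, −15 °C to reflux; then H2O, rt
Reagents that add atoms: water, O
Why: Ghosez keteniminium–alkyne [2+2] cycloaddition: Tf2O and collidine turn the tertiary amide into keteniminium ion 11, the terminal alkyne carbon attacks its electrophilic central carbon and the enamine carbon closes the ring, which places the CH2O-palmitoyl group β to the iminium carbon and the aryloxy group on the sp3 carbon of 12; hydrolysis with water alone gives 13 and keeps the released dimethylamine protonated so that it cannot add to the strained enone, and the sp3 centre forms racemic and needs no control.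

Step 6
Reactants: 13 {4-[3-(acetyloxy)-5-methylphenoxy]-3-oxocyclobut-1-en-1-yl}methyl hexadecanoate; 10 methoxyacetylene
Product: 18 {2-[3-(acetyloxy)-5-methylphenoxy]-3-hydroxy-5-methoxyphenyl}methyl hexadecanoate, via vinylketene 14 (not isolated), via alkenylcyclobutenone 15 (not isolated), via dienylketene 16 (not isolated), via cyclohexadienone 17 (not isolated)
Conditions: 10 (4 equiv), toluene, sealed tube, 80 °C, then 110 °C
Reagents that add atoms: none
Why: Heating opens 13 by four-electron conrotatory cleavage of the bond between the carbonyl carbon and the aryloxy-bearing sp3 carbon to give vinylketene 14, whose ketene C=C adds methoxyacetylene [2+2] (ketene carbon to the alkyne CH, the C3–C4 bond; ketene α-carbon to the methoxy-bearing carbon, the C5–C6 bond) to give 15; a second four-electron opening gives dienylketene 16, and six-electron disrotatory electrocyclization closes ring A through the C2–C3 bond to dienone 17, which tautomerizes to phenol 18. This is the Danheiser benzannulation of a cyclobutenone with an alkoxyacetylene, applied here to a cyclobutenone that carries an aryloxy group on its sp3 carbon. The one regiochemical demand lies in the [2+2] step and is met by the polarization of the ynol ether, whose carbon remote from oxygen is nucleophilic and bonds to the electrophilic ketene carbon, so the methoxyl ends up meta to the new hydroxyl with C4–H between them. The aryloxy donor is expected to rotate outward in the first opening, which leaves hydrogen on the inside of the triene terminus and eases the final closure, and a dienylketene of the wrong geometry can return to 15 and open again. No stereocentre is created, since the racemic sp3 carbon of 13 becomes the aromatic C2. The aryl acetate and the palmitate are spectators under these neutral thermal conditions, and an excess of the alkyne is used so that the vinylketene is captured before it can acylate the phenol being formed.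

Step 7
Reactants: 18 {2-[3-(acetyloxy)-5-methylphenoxy]-3-hydroxy-5-methoxyphenyl}methyl hexadecanoate
Product: 19 betaethrin H
Conditions: pyrrolidine (3 equiv), THF, 0 °C to rt
Reagents that add atoms: none
Why: Chemoselective aminolysis of an aryl ester: the acetate, with its phenoxide leaving group, should be cleaved by the secondary amine far faster than the alkyl palmitate, and because the ring A hydroxyl is meta to the CH2O group no quinone methide pathway can expel the palmitate.

**Compound list**
1 | orcinol (5-methylbenzene-1,3-diol) | Cc1cc(O)cc(O)c1 | starting material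
2 | 2-chloro-N,N-dimethylacetamide | CN(C)C(=O)CCl | starting material
3 | 2-(3-hydroxy-5-methylphenoxy)-N,N-dimethylacetamide | CN(C)C(=O)COc1cc(C)cc(O)c1 | intermediate
4 | 3-[2-(dimethylamino)-2-oxoethoxy]-5-methylphenyl acetate | CC(=O)Oc1cc(C)cc(OCC(=O)N(C)C)c1 | intermediate
5 | propargyl alcohol (prop-2-yn-1-ol) | C#CCO | starting material
6 | palmitoyl chloride (hexadecanoyl chloride) | CCCCCCCCCCCCCCCC(=O)Cl | starting material
7 | prop-2-yn-1-yl hexadecanoate (propargyl palmitate) | CCCCCCCCCCCCCCCC(=O)OCC#C | intermediate
8 | chloroacetaldehyde dimethyl acetal (2-chloro-1,1-dimethoxyethane) | COC(CCl)OC | starting material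
9 | sodium methoxyacetylide (not isolated) | [Na+].[C-]#COC | intermediate
10 | methoxyacetylene (methoxyethyne) | COC#C | intermediate
11 | keteniminium triflate (not isolated): N-{2-[3-(acetyloxy)-5-methylphenoxy]ethenylidene}-N-methylmethanaminium trifluoromethanesulfonate | CC(=O)Oc1cc(C)cc(OC=C=[N+](C)C)c1.[O-]S(=O)(=O)C(F)(F)F | intermediate
12 | cyclobuteniminium triflate (not isolated, racemic): N-{4-[3-(acetyloxy)-5-methylphenoxy]-3-[(hexadecanoyloxy)methyl]cyclobut-2-en-1-ylidene}-N-methylmethanaminium trifluoromethanesulfonate | CCCCCCCCCCCCCCCC(=O)OCC1=CC(=[N+](C)C)C1Oc1cc(C)cc(OC(C)=O)c1.[O-]S(=O)(=O)C(F)(F)F | intermediate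
13 | {4-[3-(acetyloxy)-5-methylphenoxy]-3-oxocyclobut-1-en-1-yl}methyl hexadecanoate (racemic) | CCCCCCCCCCCCCCCC(=O)OCC1=CC(=O)C1Oc1cc(C)cc(OC(C)=O)c1 | intermediate
14 | vinylketene (not isolated): 2-{[3-(acetyloxy)-5-methylphenoxy]methylidene}-4-oxobut-3-en-1-yl hexadecanoate, aryloxy group trans to the ketene-bearing carbon | CCCCCCCCCCCCCCCC(=O)OC/C(C=C=O)=C\Oc1cc(C)cc(OC(C)=O)c1 | intermediate
15 | alkenylcyclobutenone (not isolated, racemic): 3-[3-(acetyloxy)-5-methylphenoxy]-2-(2-methoxy-4-oxocyclobut-2-en-1-yl)prop-2-en-1-yl hexadecanoate | CCCCCCCCCCCCCCCC(=O)OC/C(C1C(=O)C=C1OC)=C\Oc1cc(C)cc(OC(C)=O)c1 | intermediate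
16 | dienylketene (not isolated): 2-{[3-(acetyloxy)-5-methylphenoxy]methylidene}-4-methoxy-6-oxohexa-3,5-dien-1-yl hexadecanoate, central double bond cis | CCCCCCCCCCCCCCCC(=O)OC/C(/C=C(OC)\C=C=O)=C\Oc1cc(C)cc(OC(C)=O)c1 | intermediate
17 | cyclohexadienone (not isolated, racemic): {6-[3-(acetyloxy)-5-methylphenoxy]-3-methoxy-5-oxocyclohexa-1,3-dien-1-yl}methyl hexadecanoate | CCCCCCCCCCCCCCCC(=O)OCC1=CC(OC)=CC(=O)C1Oc1cc(C)cc(OC(C)=O)c1 | intermediate
18 | {2-[3-(acetyloxy)-5-methylphenoxy]-3-hydroxy-5-methoxyphenyl}methyl hexadecanoate | CCCCCCCCCCCCCCCC(=O)OCc1cc(OC)cc(O)c1Oc1cc(C)cc(OC(C)=O)c1 | intermediate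
19 | betaethrin H, [3-hydroxy-2-(3-hydroxy-5-methylphenoxy)-5-methoxyphenyl]methyl hexadecanoate | CCCCCCCCCCCCCCCC(=O)OCc1cc(OC)cc(O)c1Oc1cc(C)cc(O)c1 | target

Total step count: 7
Longest linear sequence: 5 steps (steps 1, 2, 5, 6, 7)

**Steps most likely to fail**

Step 5. What may go wrong: the keteniminium ion is consumed faster than the inductively deactivated propargylic ester adds to it. It may self-condense, close onto ring B, or the palmitate carbonyl may take part in the developing vinyl cation, so that the four-membered ring does not form. The fallback takes the ester out of the cycloaddition; it sets out from 5 and 4 and comes back at 13. Propargyl alcohol 5 would be silylated (TBSCl, imidazole, CH2Cl2) to tert-butyldimethyl(prop-2-yn-1-yloxy)silane F1, a more electron-rich alkyne without a neighbouring carbonyl. Under the conditions of step 5 the keteniminium ion 11 from 4 should add it to give the cyclobuteniminium triflate F2 and, after hydrolysis, 3-{[2-({[tert-butyl(dimethyl)silyl]oxy}methyl)-4-oxocyclobut-2-en-1-yl]oxy}-5-methylphenyl acetate F3. HF·pyridine in THF would free the primary alcohol 3-{[2-(hydroxymethyl)-4-oxocyclobut-2-en-1-yl]oxy}-5-methylphenyl acetate F4 without touching the aryl acetate, and palmitoyl chloride 6 with 2,6-lutidine in CH2Cl2 would return the route to 13.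

Step 6. What may go wrong: interception of the vinylketene by the phenol already formed (aryl ester formation), ketene dimerization or oligomerization of the ynol ether, so that the phenol is obtained partly as ketene-derived esters. The customary saponification that repairs this is barred while the palmitate has to survive. The fallback gives up both esters at this stage and restores the palmitate enzymatically; it sets out from 13 and comes back at 19. 13 and 10 would be heated as in step 6 and the crude mixture treated with K2CO3 in MeOH, which cleaves the ketene-derived aryl esters together with the acetate and the palmitate to give [3-hydroxy-2-(3-hydroxy-5-methylphenoxy)-5-methoxyphenyl]methanol F5. Immobilized Candida antarctica lipase B with vinyl hexadecanoate in tert-butyl methyl ether at 40 °C should then acylate only the primary benzylic alcohol and leave both phenols free, which gives 19 directly.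

Step 7. What may go wrong: loss of chemoselectivity between the two esters, with aminolysis or transacylation reaching the benzylic palmitate or acetyl transfer to the ring A phenol. The fallback carries ring B as a silyl ether, which fluoride removes without any acyl-transfer reagent, at the price of a more electron-rich ring B in the keteniminium step; it sets out from 3 and comes back at 19. Phenol 3 would be silylated (TIPSCl, imidazole, DMF) to N,N-dimethyl-2-[3-methyl-5-(triisopropylsilyloxy)phenoxy]acetamide F6. Under the conditions of step 5 with 7 this should pass through the keteniminium triflate F7 and the cyclobuteniminium triflate F8 to {4-[3-methyl-5-(triisopropylsilyloxy)phenoxy]-3-oxocyclobut-1-en-1-yl}methyl hexadecanoate F9. Heating with 10 as in step 6 should lead by way of the vinylketene F10, the alkenylcyclobutenone F11, the dienylketene F12 and the cyclohexadienone F13 to {3-hydroxy-5-methoxy-2-[3-methyl-5-(triisopropylsilyloxy)phenoxy]phenyl}methyl hexadecanoate F14. HF·pyridine in THF at 0 °C then gives 19.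

**Further compounds**
F1 | step 5 | tert-butyldimethyl(prop-2-yn-1-yloxy)silane | C#CCO[Si](C)(C)C(C)(C)C
F2 | step 5 | N-{4-[3-(acetyloxy)-5-methylphenoxy]-3-({[tert-butyl(dimethyl)silyl]oxy}methyl)cyclobut-2-en-1-ylidene}-N-methylmethanaminium trifluoromethanesulfonate (racemic, not isolated) | CC(=O)Oc1cc(C)cc(OC2C(CO[Si](C)(C)C(C)(C)C)=CC2=[N+](C)C)c1.[O-]S(=O)(=O)C(F)(F)F
F3 | step 5 | 3-{[2-({[tert-butyl(dimethyl)silyl]oxy}methyl)-4-oxocyclobut-2-en-1-yl]oxy}-5-methylphenyl acetate (racemic) | CC(=O)Oc1cc(C)cc(OC2C(CO[Si](C)(C)C(C)(C)C)=CC2=O)c1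
F4 | step 5 | 3-{[2-(hydroxymethyl)-4-oxocyclobut-2-en-1-yl]oxy}-5-methylphenyl acetate (racemic) | CC(=O)Oc1cc(C)cc(OC2C(CO)=CC2=O)c1
F5 | step 6 | [3-hydroxy-2-(3-hydroxy-5-methylphenoxy)-5-methoxyphenyl]methanol | COc1cc(O)c(Oc2cc(C)cc(O)c2)c(CO)c1
F6 | step 7 | N,N-dimethyl-2-[3-methyl-5-(triisopropylsilyloxy)phenoxy]acetamide | CN(C)C(=O)COc1cc(C)cc(O[Si](C(C)C)(C(C)C)C(C)C)c1
F7 | step 7 | N-methyl-N-{2-[3-methyl-5-(triisopropylsilyloxy)phenoxy]ethenylidene}methanaminium trifluoromethanesulfonate (not isolated) | C[N+](C)=C=COc1cc(C)cc(O[Si](C(C)C)(C(C)C)C(C)C)c1.[O-]S(=O)(=O)C(F)(F)F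
F8 | step 7 | N-{3-[(hexadecanoyloxy)methyl]-4-[3-methyl-5-(triisopropylsilyloxy)phenoxy]cyclobut-2-en-1-ylidene}-N-methylmethanaminium trifluoromethanesulfonate (racemic, not isolated) | CCCCCCCCCCCCCCCC(=O)OCC1=CC(=[N+](C)C)C1Oc1cc(C)cc(O[Si](C(C)C)(C(C)C)C(C)C)c1.[O-]S(=O)(=O)C(F)(F)F
F9 | step 7 | {4-[3-methyl-5-(triisopropylsilyloxy)phenoxy]-3-oxocyclobut-1-en-1-yl}methyl hexadecanoate (racemic) | CCCCCCCCCCCCCCCC(=O)OCC1=CC(=O)C1Oc1cc(C)cc(O[Si](C(C)C)(C(C)C)C(C)C)c1
F10 | step 7 | 2-{[3-methyl-5-(triisopropylsilyloxy)phenoxy]methylidene}-4-oxobut-3-en-1-yl hexadecanoate (vinylketene, not isolated) | CCCCCCCCCCCCCCCC(=O)OC/C(C=C=O)=C\Oc1cc(C)cc(O[Si](C(C)C)(C(C)C)C(C)C)c1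
F11 | step 7 | 2-(2-methoxy-4-oxocyclobut-2-en-1-yl)-3-[3-methyl-5-(triisopropylsilyloxy)phenoxy]prop-2-en-1-yl hexadecanoate (racemic, not isolated) | CCCCCCCCCCCCCCCC(=O)OC/C(C1C(=O)C=C1OC)=C\Oc1cc(C)cc(O[Si](C(C)C)(C(C)C)C(C)C)c1
F12 | step 7 | 4-methoxy-2-{[3-methyl-5-(triisopropylsilyloxy)phenoxy]methylidene}-6-oxohexa-3,5-dien-1-yl hexadecanoate (dienylketene, not isolated) | CCCCCCCCCCCCCCCC(=O)OC/C(/C=C(OC)\C=C=O)=C\Oc1cc(C)cc(O[Si](C(C)C)(C(C)C)C(C)C)c1
F13 | step 7 | {3-methoxy-6-[3-methyl-5-(triisopropylsilyloxy)phenoxy]-5-oxocyclohexa-1,3-dien-1-yl}methyl hexadecanoate (racemic, not isolated) | CCCCCCCCCCCCCCCC(=O)OCC1=CC(OC)=CC(=O)C1Oc1cc(C)cc(O[Si](C(C)C)(C(C)C)C(C)C)c1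
F14 | step 7 | {3-hydroxy-5-methoxy-2-[3-methyl-5-(triisopropylsilyloxy)phenoxy]phenyl}methyl hexadecanoate | CCCCCCCCCCCCCCCC(=O)OCc1cc(OC)cc(O)c1Oc1cc(C)cc(O[Si](C(C)C)(C(C)C)C(C)C)c1
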